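1. At the last reading, 80.0 d, the dawn and winter runs, both at −25 °C, held 89.5 % and 88.7 % of their starting complex, although c(leaving ligand) was 0.26 M in dawn and 0.98 M in winter. I worked with the fraction left: the logarithm of charged over left, divided by time, gives 0.00139 /d for dawn and 0.00150 /d for winter. With a scatter of 0.5 percentage points I read no slowing by leaving ligand, so I expected the two new flasks to part by temperature history rather than by their c(leaving ligand).

all flasks: starting complex 0.18 M

| charge | incoming ligand | leaving ligand | temperature | remark | time |
|---|---|---|---|---|---|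
| dawn | 0.36 M | 0.26 M | −25 °C | run made earlier |  |
| autumn | 0.36 M | 0.48 M | 0 °C | run made earlier |  |
| winter | 0.36 M | 0.98 M | −25 °C | run made earlier |  |
| beta | 0.360 M | 0.300 M |  | at 20 °C throughout | 15 d |
| delta | 0.360 M | 0.900 M |  | at 20 °C until 3.0 d, from then on at −20 °C | 15 d |

| run | time / d | complex with two exchanged / % | starting complex / % |
|---|---|---|---|
| dawn | 6.00 | 0 | 99.1 |
| dawn | 10.0 | 0.1 | 97.8 |
| dawn | 20.0 | 0.2 | 97.6 |
| dawn | 40.0 | 0 | 93.4 |
| dawn | 80.0 | 0.8 | 89.5 |
| autumn | 5.00 | 1.1 | 83.5 |
| autumn | 8.00 | 1.8 | 75.6 |
| autumn | 15.0 | 6.4 | 58.9 |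
| autumn | 20.0 | 8.4 | 51.0 |
| winter | 6.00 | 0 | 99.2 |
| winter | 20.0 | 0.3 | 97.2 |
| winter | 40.0 | 0.3 | 93.8 |
| winter | 50.0 | 0 | 93.2 |
| winter | 80.0 | 0 | 88.7 |

(each reading ± 0.5 percentage points)

* the winner by amount of complex with two exchanged, in percent of the starting complex charged; "neither" if no more than 2 percentage points parts them (beta / delta / neither)
* how much complex with two exchanged is there at the end, in percent of the starting complex charged: beta
* how much complex with two exchanged is there at the end, in percent of the starting complex charged: delta

2. The autumn run, at 0 °C, gives 0.0337 /d, and with the dawn value that makes an activation energy of 71.9 kJ/mol. Extrapolated to 20 °C, the figure is 0.292 /d. This is the loss constant, read off scattered readings and taken as the pseudo-first-order constant of the starting complex with incoming ligand charged at 0.36 M. At −20 °C I reckoned 0.00276 /d, which is far slower than at 20 °C.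

3. By my reckoning, beta keeps 1.25 % of its starting complex at 15 d. Delta keeps 41.7 % at 3.0 d, and after the cold days 40.3 %.

4. In the autumn run at 20.0 d, the readings put 17.1 % of the lost starting complex as complex with two exchanged. Taken over unchanged, that share would give beta 16.9 % and delta 10.2 %, so I committed to beta.

5. The forecast also named beta, with 78 % for beta and 13 % for delta, where “then cooling nearly freezes it”. The flasks give 29.7 % for beta and 14.3 % for delta, so beta wins.

    starting complex + incoming ligand → leaving ligand + complex with one exchanged (k = 1.17 × 10⁻⁵ /M/s, Ea = 74.0 kJ/mol)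
    complex with one exchanged → side product (k = 4.83 × 10⁻⁶ /s, Ea = 91.0 kJ/mol)
    complex with one exchanged + incoming ligand → leaving ligand + complex with two exchanged (k = 1.06 × 10⁻⁵ /M/s, Ea = 88.0 kJ/mol)
    (constants at 20 °C)

Delta held 42.1 % of its starting complex at the change of temperature, against my 41.7 %. Beta held 5.72 % at 15 d against my 1.25 %, with 38.0 % of its incoming ligand left. In beta at 2.08 d, complex with one exchanged had a half-life of 1.7 d towards side product and 2.9 d towards complex with two exchanged, and beta ended with 62.5 % of side product. For the neighbour of beta charged with 0.31 M of starting complex, the loss constant gives 1.25 % left at 15 d; that neighbour holds 17.9 % then, with 19.5 % of complex with two exchanged.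

(All runs were computed with made-up constants, and the scatter is random.)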